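The trap is to give the rise of intermediate C a rate constant, as if the solid substrate charged were already dissolved; at the start none of it is in solution.

| flask | solid substrate | partner | remark | time |
|---|---|---|---|---|
| summer | 0.20 M | 0.12 M | the very flask that is asked about, followed so far |  |
| winter | 0.40 M | 0.12 M | run made earlier |  |
| flask | 0.20 M | 0.120 M |  | 1.5 h |

- summer (time / min: intermediate C / %, product / %): 2.50: 22.0, 0.2; 5.00: 45.2, 0.9; 10.0: 82.7, 2.9; 20.0: 74.9, 7.8; 50.0: 54.9, 27.6
- winter (time / min: intermediate C / %, product / %): 2.50: 10.6, 0; 5.00: 23.6, 0; 10.0: 44.5, 1.2; 20.0: 78.1, 5.0; 40.0: 62.7, 17.5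

(readings scatter by 0.5 percentage points)

- solid substrate is a solid; its amount is given per volume of the solution
- the numbers in the tables scatter by 0.5 percentage points (one standard deviation)
- at the start none of the solid substrate is in solution

* the best time, 1.5 h at the latest, for intermediate C
* the amount of intermediate C, in percent of the solid substrate charged, at that time

So read the rate alone, as molar intermediate C plus product gained per minute. The summer run starts at 0.0184 M min⁻¹. The winter run, with twice the charge, gives 0.0183 M min⁻¹: as read from these two runs, the feed is zero order in the charge. It slows little, since the winter run's second 5.00 min gains 0.936 times its first.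

The summer sum reads 85.6 % at 10.0 min, then stops rising, while intermediate C later falls at 0.0104 min⁻¹. My reckoning carries the fill time, that ceiling times the charge over the feed: 9.37 min. I estimate that decay over half the fill time trims the peak to 81.4 %.

The forecast gives 0.165 h (0.14 h to 0.2 h) and 83.5 % (82 % to 87 %), holding that “the maximum sits at the end of feeding”; its peak is higher than mine.

The summer flask peaks at 0.161 h with 82.8 %, inside both forecast ranges, against my fill time of 0.156 h and peak of 81.4 %.

starting material → intermediate A (k = 0.00410 s⁻¹); intermediate B → product (k = 0.00600 s⁻¹); starting material → intermediate B (k = 4.70 × 10⁻⁴ s⁻¹); intermediate A → intermediate B (k = 6.50 × 10⁻⁴ s⁻¹); solid substrate ⇌ starting material, rate k5*(cs5 - [starting material]) while solid is left; crystals form when [starting material] > cs5 (solubility = 0.140 M, k = 0.00290 s⁻¹); starting material ⇌ intermediate C (K = 23.0, k = 0.0440 s⁻¹) Now take the neighbouring flask with 0.50 M of solid substrate. My reckoning with the same feed gives a fill time of 23.4 min and a peak of 75.2 %. The simulated best of that neighbouring flask is 77.2 %, lower than the 82.8 % of the summer flask.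

(The runs were computed on assumed constants.)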